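**Retrosynthetic overview**

1. Endgame on the finished 14-membered carbocycle: the C7 acetate goes on last; the 1,2-dioxane (third ring formed) closes by transannular SN2 of a C8 hydroperoxide (from perhydrolysis of a 7S,8S-epoxide at C8) onto an inverted C11 allylic chloride.
2. Carbocycle (second ring formed): intramolecular B-alkyl Suzuki coupling at C4–C5 between the C5=C6 vinyl group and an (E)-vinyl iodide.
3. Lactone (first ring formed) and the key C1–C2 bond: intermolecular, auxiliary-controlled allylboration of (E)-3-iodobut-2-enal (fragment B) by a γ-substituted 2-(alkoxycarbonyl)allylboronate (fragment A), then lactonization.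
4. Fragment A from geranyl acetate (C6–C11, C19): ynone and Noyori reduction (C11), alkyne hydration (C12, C20), Z-selective Wittig (C13, C14, C1), methylenation (C5), Wittig with a borylated ylide (C15–C17).
5. Fragment B from but-2-yn-1-ol by hydrozirconation–iodination and oxidation (C2–C4, C18).

Assumption: positions are cited by cembrane numbering (C1–C20; lactone carbons C15–C17), and the 8-phenylmenthyl ester has to shield the face that gives the 1S lactone, the enantiomer of the auxiliary that does so being chosen by a trial run.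

**Route**

Step 1
Reactants: 1 geranyl acetate
Product: 2 (2E)-5-(3,3-dimethyloxiran-2-yl)-3-methylpent-2-en-1-yl acetate (racemic epoxide)
Conditions: m-CPBA (1.05 equiv), CH2Cl2, 0 °C
Reagents that add atoms: m-chloroperbenzoic acid, OOC(=O)c1cccc(Cl)c1
Why: Prilezhaev epoxidation picks the electron-rich 6,7-olefin over the olefin deactivated by the allylic acetate; the epoxide is only a cleavage handle, so its configuration does not matter.

Step 2
Reactants: 2 (2E)-5-(3,3-dimethyloxiran-2-yl)-3-methylpent-2-en-1-yl acetate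
Product: 3 (2E)-3-methyl-6-oxohex-2-en-1-yl acetate
Conditions: H5IO6 (1.2 equiv), THF/H2O, 0 °C
Reagents that add atoms: none
Why: Periodic acid hydrolyses the epoxide and cleaves the glycol (Malaprade cleavage), unmasking the C11 aldehyde of a chain whose E-olefin (future C7/C8) is inherited from geraniol.

Step 3
Reactants: 3 (2E)-3-methyl-6-oxohex-2-en-1-yl acetate; 4 ethynyl(trimethyl)silane
Product: 6 (2E)-6-hydroxy-3-methyl-8-(trimethylsilyl)oct-2-en-7-yn-1-yl acetate (racemic), via lithium acetylide 5 (not isolated)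
Conditions: 4 (1.2 equiv), n-BuLi (1.15 equiv), THF, −78 °C; then 3, −78 °C; H2O
Reagents that add atoms: none
Why: 1,2-Addition of the lithium acetylide to the aldehyde at −78 °C outruns attack on the acetate and brings in C12 and C20; the racemic carbinol is corrected in the next two steps.

Step 4
Reactants: 6 (2E)-6-hydroxy-3-methyl-8-(trimethylsilyl)oct-2-en-7-yn-1-yl acetate
Product: 7 (2E)-3-methyl-6-oxo-8-(trimethylsilyl)oct-2-en-7-yn-1-yl acetate
Conditions: Dess–Martin periodinane (1.3 equiv), CH2Cl2, 0 → 25 °C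
Reagents that add atoms: none
Why: Dess–Martin oxidation of the secondary propargylic alcohol gives the ynone under conditions that leave the silylalkyne and the acetate untouched.

Step 5
Reactants: 7 (2E)-3-methyl-6-oxo-8-(trimethylsilyl)oct-2-en-7-yn-1-yl acetate
Product: 8 (2E,6S)-6-hydroxy-3-methyl-8-(trimethylsilyl)oct-2-en-7-yn-1-yl acetate
Conditions: Ru[(S,S)-TsDPEN](p-cymene) (2 mol %), i-PrOH, 25 °C
Reagents that add atoms: none
Why: Noyori asymmetric transfer hydrogenation of the ynone, in which the alkynyl group takes the place of the aryl group, sets C11 as S under catalyst control.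

Step 6
Reactants: 8 (2E,6S)-6-hydroxy-3-methyl-8-(trimethylsilyl)oct-2-en-7-yn-1-yl acetate
Product: 9 (2E,6S)-6-(tert-butyldimethylsilyloxy)-3-methyl-8-(trimethylsilyl)oct-2-en-7-yn-1-yl acetate
Conditions: TBSCl (1.3 equiv), imidazole (2.5 equiv), DMF, 25 °C
Reagents that add atoms: tert-butyldimethylsilyl chloride, CC(C)(C)[Si](C)(C)Cl
Why: Silyl ether formation protects the C11 carbinol for the basic steps that follow.

Step 7
Reactants: 9 (2E,6S)-6-(tert-butyldimethylsilyloxy)-3-methyl-8-(trimethylsilyl)oct-2-en-7-yn-1-yl acetate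
Product: 10 (2E,6S)-6-(tert-butyldimethylsilyloxy)-3-methyloct-2-en-7-yn-1-ol
Conditions: K2CO3 (0.5 equiv), MeOH, 25 °C
Reagents that add atoms: none
Why: Base-catalysed methanolysis removes the alkynyl silyl group and the acetate in one operation (protodesilylation and transesterification) while the silyl ether stays.

Step 8
Reactants: 10 (2E,6S)-6-(tert-butyldimethylsilyloxy)-3-methyloct-2-en-7-yn-1-ol
Product: 11 (3S,6E)-3-(tert-butyldimethylsilyloxy)-8-hydroxy-6-methyloct-6-en-2-one
Conditions: (Ph3P)AuNTf2 (2 mol %), H2O (5 equiv), 1,4-dioxane, 50 °C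
Reagents that add atoms: water, O
Why: Gold-catalysed Markovnikov hydration of the terminal alkyne gives the methyl ketone (C12 with C20) without touching C11, because no enolizing base or strong acid is present.

Step 9
Reactants: 11 (3S,6E)-3-(tert-butyldimethylsilyloxy)-8-hydroxy-6-methyloct-6-en-2-one; 12 (3-hydroxypropyl)triphenylphosphonium bromide
Product: 14 (2E,6S,7Z)-6-(tert-butyldimethylsilyloxy)-3,7-dimethyldeca-2,7-diene-1,10-diol, via oxido ylide 13 (not isolated)
Conditions: 12 (3 equiv), KN(SiMe3)2 (6 equiv), THF, 0 °C; then 11, −78 → 25 °C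
Reagents that add atoms: none
Why: Wittig olefination of the α-silyloxy methyl ketone by the non-stabilized ylide is Z-selective (Still-type effect of the α-oxygen substituent), putting C11 and C14 cis on the new C12=C13 bond.

Step 10
Reactants: 14 (2E,6S,7Z)-6-(tert-butyldimethylsilyloxy)-3,7-dimethyldeca-2,7-diene-1,10-diol
Product: 15 (2E,6S,7Z)-6-(tert-butyldimethylsilyloxy)-10-hydroxy-3,7-dimethyldeca-2,7-dienal
Conditions: MnO2 (15 equiv), CH2Cl2, 25 °C
Reagents that add atoms: none
Why: Activated MnO2 oxidizes only the allylic primary alcohol, giving the E-enal and leaving the homoallylic C1 alcohol.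

Step 11
Reactants: 15 (2E,6S,7Z)-6-(tert-butyldimethylsilyloxy)-10-hydroxy-3,7-dimethyldeca-2,7-dienal
Product: 16 (3Z,5S,8E)-5-(tert-butyldimethylsilyloxy)-4,8-dimethylundeca-3,8,10-trien-1-ol
Conditions: Ph3PCH3Br (3 equiv), KOt-Bu (2.9 equiv), THF, 0 °C; then 15, 0 °C
Reagents that add atoms: methyltriphenylphosphonium bromide, C[P+](c1ccccc1)(c1ccccc1)c1ccccc1.[Br-]
Why: Wittig methylenation of the enal adds C5 and gives the 1,3-diene whose terminal vinyl group is the later hydroboration site, addition to the aldehyde being faster than any γ-deprotonation that could scramble the C7=C8 geometry.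

Step 12
Reactants: 16 (3Z,5S,8E)-5-(tert-butyldimethylsilyloxy)-4,8-dimethylundeca-3,8,10-trien-1-ol
Product: 17 (3Z,5S,8E)-5-(tert-butyldimethylsilyloxy)-4,8-dimethylundeca-3,8,10-trienal
Conditions: Dess–Martin periodinane (1.3 equiv), pyridine (3 equiv), CH2Cl2, 0 °C; used at once
Reagents that add atoms: none
Why: Buffered Dess–Martin oxidation gives the β,γ-unsaturated aldehyde without acid or base that could move the C12=C13 bond into conjugation.

Step 13
Reactants: 18 8-phenylmenthol (the enantiomer that gives the 1S lactone in step 19); 19 bromoacetyl bromide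
Product: 20 8-phenylmenthyl bromoacetate
Conditions: 19 (1.2 equiv), pyridine (1.3 equiv), CH2Cl2, 0 °C
Reagents that add atoms: none
Why: Acylation of the auxiliary alcohol by the acid bromide (esterification) puts the future C15–C16 unit on the chiral ester.

Step 14
Reactants: 20 8-phenylmenthyl bromoacetate
Product: 22 8-phenylmenthyl (triphenylphosphoranylidene)acetate, via phosphonium bromide 21 (not isolated)
Conditions: PPh3 (1.05 equiv), toluene, 25 °C; then aq. NaOH, CH2Cl2, 0 °C
Reagents that add atoms: triphenylphosphine, c1ccc(cc1)P(c1ccccc1)c1ccccc1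
Why: SN2 quaternization of triphenylphosphine by the α-bromo ester and deprotonation give the ester-stabilized ylide.

Step 15
Reactants: 22 8-phenylmenthyl (triphenylphosphoranylidene)acetate; 23 2-(iodomethyl)-4,4,5,5-tetramethyl-1,3,2-dioxaborolane
Product: 25 8-phenylmenthyl 3-(4,4,5,5-tetramethyl-1,3,2-dioxaborolan-2-yl)-2-(triphenylphosphoranylidene)propanoate, via phosphonium iodide 24 (not isolated)
Conditions: 22 (2.0 equiv), 23 (1.0 equiv), CH2Cl2, 25 °C; phosphonium iodide filtered off
Reagents that add atoms: none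
Why: C-Alkylation of the stabilized ylide by the (iodomethyl)boronate followed by transylidation with a second equivalent of ylide gives the α-(borylmethyl) ylide, the usual way to α-substituted stabilized ylides.

Step 16
Reactants: 17 (3Z,5S,8E)-5-(tert-butyldimethylsilyloxy)-4,8-dimethylundeca-3,8,10-trienal; 25 borylated ylide
Product: 26 8-phenylmenthyl (2E,5Z,7S,10E)-7-(tert-butyldimethylsilyloxy)-6,10-dimethyl-2-[(4,4,5,5-tetramethyl-1,3,2-dioxaborolan-2-yl)methyl]trideca-2,5,10,12-tetraenoate (fragment A)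
Conditions: 25 (1.3 equiv), CH2Cl2, 25 → 40 °C
Reagents that add atoms: none
Why: Wittig olefination with the α,α-disubstituted stabilized ylide is E-selective, placing the C14 chain trans to the ester and cis to the CH2B group, the geometry that the allylboration turns into a syn adduct.

Step 17
Reactants: 27 but-2-yn-1-ol
Product: 29 (2E)-3-iodobut-2-en-1-ol, via alkenylzirconocene 28 (not isolated)
Conditions: Cp2Zr(H)Cl (2.5 equiv), THF, 25 → 40 °C; then I2 (1.2 equiv), 0 °C
Reagents that add atoms: iodine, II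
Why: Syn hydrozirconation places zirconium on the methyl-bearing alkyne carbon after equilibration, and iodinolysis with retention gives the E-vinyl iodide (iodine trans to CH2OH).

Step 18
Reactants: 29 (2E)-3-iodobut-2-en-1-ol
Product: 30 (2E)-3-iodobut-2-enal (fragment B)
Conditions: MnO2 (15 equiv), CH2Cl2, 25 °C, dark
Reagents that add atoms: none
Why: MnO2 oxidation of the allylic alcohol gives the β-iodoenal without loss of olefin geometry.

Step 19 (key step)
Reactants: 26 allylboronate (fragment A); 30 (2E)-3-iodobut-2-enal (fragment B)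
Product: 32 (4S,5R)-4-[(2Z,4S,7E)-4-(tert-butyldimethylsilyloxy)-3,7-dimethyldeca-2,7,9-trien-1-yl]-5-[(1E)-2-iodoprop-1-en-1-yl]-3-methylideneoxolan-2-one (H1/H2 cis; the R label at the carbinol carbon is only due to iodine priority), via homoallyl borate 31 (not isolated)
Conditions: 30 (1.5 equiv), 4 Å molecular sieves, toluene, 60 °C, 48 h; then pyridinium p-toluenesulfonate (20 mol %), 40 °C
Reagents that add atoms: none
Why: Intermolecular allylboration through a closed six-membered chair transition state converts the reagent geometry into the syn C1/C2 relationship and, after lactonization with release of the auxiliary, the cis-lactone, while the 8-phenylmenthyl ester shields one face of the allyl unit and so fixes the absolute configuration.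

Step 20
Reactants: 32 seco-lactone diene
Product: 33 (4S,5R)-4-[(2Z,4S)-4-(tert-butyldimethylsilyloxy)-6-[(2S,3S)-3-ethenyl-2-methyloxiran-2-yl]-3-methylhex-2-en-1-yl]-5-[(1E)-2-iodoprop-1-en-1-yl]-3-methylideneoxolan-2-one
Conditions: 1,2:4,5-di-O-isopropylidene-β-L-erythro-2,3-hexodiulo-2,6-pyranose (ent-Shi ketone, 3 equiv), KHSO5 (1.5 equiv, as 2KHSO5·KHSO4·K2SO4), NaHCO3, aq. Na2EDTA, MeCN, 0 °C, pH 7–8
Reagents that add atoms: potassium peroxymonosulfate, [K+].[O-]S(=O)(=O)OO
Why: Shi asymmetric epoxidation by the chiral dioxirane attacks the trisubstituted olefin of the diene, the most electron-rich site, and the L-fructose-derived ketone delivers oxygen to the face that gives the 7S,8S vinyl epoxide at a pH that spares the lactone.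

Step 21
Reactants: 33 vinyl epoxide lactone
Product: 35 (1S,2S,3E,7S,8S,11S,12Z)-11-(tert-butyldimethylsilyloxy)-7,8-epoxycembra-3,12,15(17)-trien-16,2-olide, via alkylborane 34 (not isolated)
Conditions: 9-BBN (1.6 equiv), THF, 0 → 25 °C; then slow addition to Pd(dppf)Cl2 (20 mol %), AsPh3 (20 mol %), Cs2CO3 (3 equiv), DMF/THF/H2O, 25 °C, 1 mM
Reagents that add atoms: none
Why: Chemoselective anti-Markovnikov hydroboration of the monosubstituted vinyl group and intramolecular B-alkyl Suzuki–Miyaura coupling with the vinyl iodide at high dilution close the 14-membered ring at C4–C5 with retention of the E geometry.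

Step 22
Reactants: 35 macrocyclic silyl ether
Product: 36 (1S,2S,3E,7S,8S,11S,12Z)-7,8-epoxy-11-hydroxycembra-3,12,15(17)-trien-16,2-olide
Conditions: Bu4NF (1.5 equiv), AcOH (1.5 equiv), THF, 0 → 25 °C
Reagents that add atoms: none
Why: Buffered fluoride-mediated desilylation frees the C11 allylic alcohol without opening the epoxide or adding to the methylene lactone.

Step 23
Reactants: 36 macrocyclic allylic alcohol
Product: 37 (1S,2S,3E,7S,8S,11R,12Z)-11-chloro-7,8-epoxycembra-3,12,15(17)-trien-16,2-olide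
Conditions: PPh3 (1.3 equiv), hexachloroacetone (5 equiv), CH2Cl2, −20 → 0 °C
Reagents that add atoms: hexachloroacetone, ClC(Cl)(Cl)C(=O)C(Cl)(Cl)Cl
Why: Appel-type chlorination under Magid conditions replaces the allylic hydroxyl by chloride through SN2 attack on the alkoxyphosphonium ion, inverting C11 to R with little allylic transposition.

Step 24
Reactants: 37 macrocyclic allylic chloride
Product: 38 (1S,2S,3E,7S,8R,11R,12Z)-11-chloro-8-hydroperoxy-7-hydroxycembra-3,12,15(17)-trien-16,2-olide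
Conditions: H2O2 (anhydrous, in Et2O, 10 equiv), H3PMo12O40 (5 mol %), Et2O, 25 °C
Reagents that add atoms: hydrogen peroxide, OO
Why: Acid-catalysed perhydrolysis opens the trisubstituted epoxide at its tertiary carbon with inversion (borderline SN2), giving the 8R hydroperoxide next to the 7S alcohol.

Step 25
Reactants: 38 chloro hydroperoxide
Product: 39 (1S,2S,3E,7S,8R,11S,12Z)-8,11-epidioxy-7-hydroxycembra-3,12,15(17)-trien-16,2-olide
Conditions: Cs2CO3 (1.5 equiv), DMF, 0 °C
Reagents that add atoms: none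
Why: Intramolecular (6-exo-tet, transannular) SN2 displacement of the allylic chloride by the peroxide anion closes the 1,2-dioxane and inverts C11 back to S, so that C7 and C12 end up cis on the new ring.

Step 26
Reactants: 39 7-O-deacetyl denticulatolide
Product: 40 denticulatolide
Conditions: Ac2O (3 equiv), pyridine, 4-(dimethylamino)pyridine (10 mol %), CH2Cl2, 0 → 25 °C
Reagents that add atoms: acetic anhydride, CC(=O)OC(C)=O
Why: Nucleophile-catalysed acetylation (esterification) of the hindered C7 alcohol completes the target.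

**Compound list**

1 | geranyl acetate | CC(=O)OC/C=C(\C)CCC=C(C)C | starting material
2 | (2E)-5-(3,3-dimethyloxiran-2-yl)-3-methylpent-2-en-1-yl acetate (racemic) | CC(=O)OC/C=C(\C)CCC1OC1(C)C | intermediate
3 | (2E)-3-methyl-6-oxohex-2-en-1-yl acetate | CC(=O)OC/C=C(\C)CCC=O | intermediate
4 | ethynyl(trimethyl)silane | C#C[Si](C)(C)C | starting material
5 | lithium (trimethylsilyl)acetylide | [Li]C#C[Si](C)(C)C | intermediate (not isolated)
6 | (2E)-6-hydroxy-3-methyl-8-(trimethylsilyl)oct-2-en-7-yn-1-yl acetate (racemic) | CC(=O)OC/C=C(\C)CCC(O)C#C[Si](C)(C)C | intermediate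
7 | (2E)-3-methyl-6-oxo-8-(trimethylsilyl)oct-2-en-7-yn-1-yl acetate | CC(=O)OC/C=C(\C)CCC(=O)C#C[Si](C)(C)C | intermediate
8 | (2E,6S)-6-hydroxy-3-methyl-8-(trimethylsilyl)oct-2-en-7-yn-1-yl acetate | CC(=O)OC/C=C(\C)CC[C@H](O)C#C[Si](C)(C)C | intermediate
9 | (2E,6S)-6-(tert-butyldimethylsilyloxy)-3-methyl-8-(trimethylsilyl)oct-2-en-7-yn-1-yl acetate | CC(=O)OC/C=C(\C)CC[C@H](O[Si](C)(C)C(C)(C)C)C#C[Si](C)(C)C | intermediate
10 | (2E,6S)-6-(tert-butyldimethylsilyloxy)-3-methyloct-2-en-7-yn-1-ol | OC/C=C(\C)CC[C@H](O[Si](C)(C)C(C)(C)C)C#C | intermediate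
11 | (3S,6E)-3-(tert-butyldimethylsilyloxy)-8-hydroxy-6-methyloct-6-en-2-one | OC/C=C(\C)CC[C@H](O[Si](C)(C)C(C)(C)C)C(C)=O | intermediate
12 | (3-hydroxypropyl)triphenylphosphonium bromide | OCCC[P+](c1ccccc1)(c1ccccc1)c1ccccc1.[Br-] | starting material
13 | potassium 3-(triphenylphosphoranylidene)propan-1-olate | [K+].[O-]CCC=P(c1ccccc1)(c1ccccc1)c1ccccc1 | intermediate (not isolated)
14 | (2E,6S,7Z)-6-(tert-butyldimethylsilyloxy)-3,7-dimethyldeca-2,7-diene-1,10-diol | OC/C=C(\C)CC[C@H](O[Si](C)(C)C(C)(C)C)/C(C)=C\CCO | intermediate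
15 | (2E,6S,7Z)-6-(tert-butyldimethylsilyloxy)-10-hydroxy-3,7-dimethyldeca-2,7-dienal | O=C/C=C(\C)CC[C@H](O[Si](C)(C)C(C)(C)C)/C(C)=C\CCO | intermediate
16 | (3Z,5S,8E)-5-(tert-butyldimethylsilyloxy)-4,8-dimethylundeca-3,8,10-trien-1-ol | C=C/C=C(\C)CC[C@H](O[Si](C)(C)C(C)(C)C)/C(C)=C\CCO | intermediate
17 | (3Z,5S,8E)-5-(tert-butyldimethylsilyloxy)-4,8-dimethylundeca-3,8,10-trienal | C=C/C=C(\C)CC[C@H](O[Si](C)(C)C(C)(C)C)/C(C)=C\CC=O | intermediate
18 | 8-phenylmenthol, 5-methyl-2-(2-phenylpropan-2-yl)cyclohexan-1-ol (one enantiomer; auxiliary stereochemistry not shown here or in its esters) | CC(C)(c1ccccc1)C1CCC(C)CC1O | starting material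
19 | bromoacetyl bromide | BrCC(Br)=O | starting material
20 | 8-phenylmenthyl bromoacetate | CC(C)(c1ccccc1)C1CCC(C)CC1OC(=O)CBr | intermediate
21 | [2-oxo-2-(8-phenylmenthyloxy)ethyl]triphenylphosphonium bromide | CC(C)(c1ccccc1)C1CCC(C)CC1OC(=O)C[P+](c1ccccc1)(c1ccccc1)c1ccccc1.[Br-] | intermediate (not isolated)
22 | 8-phenylmenthyl (triphenylphosphoranylidene)acetate | CC(C)(c1ccccc1)C1CCC(C)CC1OC(=O)C=P(c1ccccc1)(c1ccccc1)c1ccccc1 | intermediate
23 | 2-(iodomethyl)-4,4,5,5-tetramethyl-1,3,2-dioxaborolane | ICB1OC(C)(C)C(C)(C)O1 | starting material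
24 | [1-(8-phenylmenthyloxycarbonyl)-2-(pinacolboryl)ethyl]triphenylphosphonium iodide | CC(C)(c1ccccc1)C1CCC(C)CC1OC(=O)C(CB1OC(C)(C)C(C)(C)O1)[P+](c1ccccc1)(c1ccccc1)c1ccccc1.[I-] | intermediate (not isolated)
25 | 8-phenylmenthyl 3-(4,4,5,5-tetramethyl-1,3,2-dioxaborolan-2-yl)-2-(triphenylphosphoranylidene)propanoate | CC(C)(c1ccccc1)C1CCC(C)CC1OC(=O)C(CB1OC(C)(C)C(C)(C)O1)=P(c1ccccc1)(c1ccccc1)c1ccccc1 | intermediate
26 | 8-phenylmenthyl (2E,5Z,7S,10E)-7-(tert-butyldimethylsilyloxy)-6,10-dimethyl-2-[(pinacolboryl)methyl]trideca-2,5,10,12-tetraenoate | C=C/C=C(\C)CC[C@H](O[Si](C)(C)C(C)(C)C)/C(C)=C\C/C=C(\CB1OC(C)(C)C(C)(C)O1)C(=O)OC1CC(C)CCC1C(C)(C)c1ccccc1 | intermediate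
27 | but-2-yn-1-ol | CC#CCO | starting material
28 | (E)-alkenylzirconocene chloride of but-2-yn-1-ol (O-zirconated) | C/C([Zr](Cl)(C1C=CC=C1)C1C=CC=C1)=C\CO[Zr](Cl)(C1C=CC=C1)C1C=CC=C1 | intermediate (not isolated)
29 | (2E)-3-iodobut-2-en-1-ol | C/C(I)=C\CO | intermediate
30 | (2E)-3-iodobut-2-enal | C/C(I)=C\C=O | intermediate
31 | syn homoallyl pinacol borate of the 8-phenylmenthyl ester (1S; H1/H2 syn) | C=C/C=C(\C)CC[C@H](O[Si](C)(C)C(C)(C)C)/C(C)=C\C[C@@H](C(=C)C(=O)OC1CC(C)CCC1C(C)(C)c1ccccc1)[C@@H](OB1OC(C)(C)C(C)(C)O1)/C=C(\C)I | intermediate (not isolated)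
32 | (4S,5R)-4-[(2Z,4S,7E)-4-(tert-butyldimethylsilyloxy)-3,7-dimethyldeca-2,7,9-trien-1-yl]-5-[(1E)-2-iodoprop-1-en-1-yl]-3-methylideneoxolan-2-one | C=C/C=C(\C)CC[C@H](O[Si](C)(C)C(C)(C)C)/C(C)=C\C[C@@H]1[C@H](/C=C(\C)I)OC(=O)C1=C | intermediate
33 | (4S,5R)-4-[(2Z,4S)-4-(tert-butyldimethylsilyloxy)-6-[(2S,3S)-3-ethenyl-2-methyloxiran-2-yl]-3-methylhex-2-en-1-yl]-5-[(1E)-2-iodoprop-1-en-1-yl]-3-methylideneoxolan-2-one | C=C[C@@H]1O[C@@]1(C)CC[C@H](O[Si](C)(C)C(C)(C)C)/C(C)=C\C[C@@H]1[C@H](/C=C(\C)I)OC(=O)C1=C | intermediate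
34 | B-alkyl-9-borabicyclo[3.3.1]nonane from 33 (boron on C5) | B1(C2CCCC1CCC2)CC[C@@H]1O[C@@]1(C)CC[C@H](O[Si](C)(C)C(C)(C)C)/C(C)=C\C[C@@H]1[C@H](/C=C(\C)I)OC(=O)C1=C | intermediate (not isolated)
35 | (1S,2S,3E,7S,8S,11S,12Z)-11-(tert-butyldimethylsilyloxy)-7,8-epoxycembra-3,12,15(17)-trien-16,2-olide | C=C1C(=O)O[C@H]2/C=C(\C)CC[C@@H]3O[C@@]3(C)CC[C@H](O[Si](C)(C)C(C)(C)C)/C(C)=C\C[C@@H]12 | intermediate
36 | (1S,2S,3E,7S,8S,11S,12Z)-7,8-epoxy-11-hydroxycembra-3,12,15(17)-trien-16,2-olide | C=C1C(=O)O[C@H]2/C=C(\C)CC[C@@H]3O[C@@]3(C)CC[C@H](O)/C(C)=C\C[C@@H]12 | intermediate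
37 | (1S,2S,3E,7S,8S,11R,12Z)-11-chloro-7,8-epoxycembra-3,12,15(17)-trien-16,2-olide | C=C1C(=O)O[C@H]2/C=C(\C)CC[C@@H]3O[C@@]3(C)CC[C@@H](Cl)/C(C)=C\C[C@@H]12 | intermediate
38 | (1S,2S,3E,7S,8R,11R,12Z)-11-chloro-8-hydroperoxy-7-hydroxycembra-3,12,15(17)-trien-16,2-olide | C=C1C(=O)O[C@H]2/C=C(\C)CC[C@H](O)[C@@](OO)(C)CC[C@@H](Cl)/C(C)=C\C[C@@H]12 | intermediate
39 | (1S,2S,3E,7S,8R,11S,12Z)-8,11-epidioxy-7-hydroxycembra-3,12,15(17)-trien-16,2-olide | C=C1C(=O)O[C@H]2/C=C(\C)CC[C@H](O)[C@@]3(C)CC[C@H](OO3)/C(C)=C\C[C@@H]12 | intermediate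
40 | denticulatolide, (1S,2S,3E,7S,8R,11S,12Z)-7-acetoxy-8,11-epidioxycembra-3,12,15(17)-trien-16,2-olide | C=C1C(=O)O[C@H]2/C=C(\C)CC[C@H](OC(C)=O)[C@@]3(C)CC[C@H](OO3)/C(C)=C\C[C@@H]12 | target

**Step count and risks**

Total steps: 26. Longest linear sequence: 21 (steps 1–12, 16, 19–26).

Three steps most likely to fail:

Step 19 (key allylboration). The facial control by the ester auxiliary and the thermal reactivity of the hindered boronate are the least precedented part of the route, as is the borylated ylide of steps 15–16 that feeds it. Fallback: leave the route at aldehyde 17 and make the C1–C2 bond by a ligand-controlled, chromium-catalysed Nozaki–Hiyama-type allylation instead. [1-(Methoxycarbonyl)vinyl]diisobutylalane (from methyl propiolate, i-Bu2AlH and N-methylmorpholine N-oxide) adds to 17 to give the Baylis–Hillman-type alcohol F1. MsCl/Et3N then LiBr convert it by SN2' into the (Z)-2-(bromomethyl)enoate F2. CrCl2 (10 mol %) with a chiral carbazole-bis(oxazoline) ligand, Mn powder and Cp2ZrCl2 couples it with 30 to the syn hydroxy methyl ester F3, which pyridinium p-toluenesulfonate lactonizes, rejoining the route at 32.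

Step 21 (macrocyclization). Ring closure competes with oligomerization and protodeboronation, the aqueous base can attack the lactone, and the allylic lactone C–O bond is a possible site for the palladium catalyst. Fallback: from 33, hydroborate as before but oxidize (NaBO3·4H2O) to the primary alcohol F4. I2/PPh3/imidazole convert it into the primary iodide F5. Zinc insertion (Zn dust, LiCl, THF) gives the alkylzinc iodide F6, and a base-free intramolecular Negishi coupling (Pd2(dba)3, SPhos, THF, high dilution) closes the ring and returns to 35.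

Step 25 (with step 23 that prepares it). The two consecutive inversions at the allylic C11 can leak through ionization or allylic transposition, and the transannular SN2 needs a favourable ring conformation. Fallback: from 36, keep the free C11 alcohol and perhydrolyse the epoxide (H2O2, H3PMo12O40, Et2O) to the dihydroxy hydroperoxide F7. Acid catalysis (Sc(OTf)3, 5 mol %, CH2Cl2, 0 °C) then closes the dioxane by capture of the allyl cation by the C8 hydroperoxide. The cis-bridged dioxane is separated from any C11 epimer and the route continues at 39, avoiding both the chloride and the basic step.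

Further compounds
F1 | step 19 | methyl (5Z,7S,10E)-7-(tert-butyldimethylsilyloxy)-3-hydroxy-6,10-dimethyl-2-methylidenetrideca-5,10,12-trienoate (mixture at C3) | C=C/C=C(\C)CC[C@H](O[Si](C)(C)C(C)(C)C)/C(C)=C\CC(O)C(=C)C(=O)OC
F2 | step 19 | methyl (2Z,5Z,7S,10E)-2-(bromomethyl)-7-(tert-butyldimethylsilyloxy)-6,10-dimethyltrideca-2,5,10,12-tetraenoate | C=C/C=C(\C)CC[C@H](O[Si](C)(C)C(C)(C)C)/C(C)=C\C/C=C(\CBr)C(=O)OC
F3 | step 19 | syn hydroxy methyl ester (open form of 32; 1S with H1/H2 syn) | C=C/C=C(\C)CC[C@H](O[Si](C)(C)C(C)(C)C)/C(C)=C\C[C@@H](C(=C)C(=O)OC)[C@@H](O)/C=C(\C)I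
F4 | step 21 | primary alcohol from 33 (CH2CH2OH on the epoxide carbon C7) | OCC[C@@H]1O[C@@]1(C)CC[C@H](O[Si](C)(C)C(C)(C)C)/C(C)=C\C[C@@H]1[C@H](/C=C(\C)I)OC(=O)C1=C
F5 | step 21 | primary iodide from F4 | ICC[C@@H]1O[C@@]1(C)CC[C@H](O[Si](C)(C)C(C)(C)C)/C(C)=C\C[C@@H]1[C@H](/C=C(\C)I)OC(=O)C1=C
F6 | step 21 | alkylzinc iodide from F5 | I[Zn]CC[C@@H]1O[C@@]1(C)CC[C@H](O[Si](C)(C)C(C)(C)C)/C(C)=C\C[C@@H]1[C@H](/C=C(\C)I)OC(=O)C1=C
F7 | step 25 | (1S,2S,3E,7S,8R,11S,12Z)-8-hydroperoxy-7,11-dihydroxycembra-3,12,15(17)-trien-16,2-olide | C=C1C(=O)O[C@H]2/C=C(\C)CC[C@H](O)[C@@](OO)(C)CC[C@H](O)/C(C)=C\C[C@@H]12
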